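**Plan**
Rings: A carries OMe, B is the para-phenylene, C carries OH, D is the meta-phenylene. The retrosynthesis cuts (i) the bond from ring A to the CH2 of the A–D bridge, (ii) the CH2–CH2 bond region of the B–C bridge, and (iii) the two diaryl ether C–O bonds.
Enabling feature: the ring A carbon that carries the A–D bridge is para to the OMe-bearing carbon and meta to the O–B carbon. This is where a 2-aryloxyanisole is acylated, so ring A enters unfunctionalised.
Forward: two SNAr etherifications give the A–O–B and C–O–D halves. Wittig olefination and hydrogenation join them through the B–C bridge to an open-chain arylacetic acid.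
The only ring, the 20-membered macrocycle, closes last by intramolecular Friedel–Crafts acylation. Ionic hydrogenation of the ketone and removal of the mesylate finish the route.
Stereochemistry: the target has no stereocentre; the stilbene E/Z mixture is erased by hydrogenation.

Key step: step 10

Remark: pakyonol as drawn is achiral (no stereocentre, no fixed stereogenic axis), so "single enantiomer" is taken to mean the compound itself and no absolute stereocontrol is planned.

**Route**

Step 1
Reactants: 1 guaiacol; 2 4-fluorobenzaldehyde
Product: 3 4-(2-methoxyphenoxy)benzaldehyde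
Conditions: K2CO3, DMF, 130 °C
Reagents that add atoms: none
Why: SNAr (addition–elimination) of the guaiacol phenoxide on a fluoroarene activated by the para-formyl group is a standard diaryl ether synthesis.

Step 2
Reactants: 3 4-(2-methoxyphenoxy)benzaldehyde
Product: 4 [4-(2-methoxyphenoxy)phenyl]methanol
Conditions: NaBH4, MeOH, 0 °C
Reagents that add atoms: none
Why: Borohydride reduction of an aromatic aldehyde to the benzylic alcohol, with the ethers untouched.

Step 3
Reactants: 4 [4-(2-methoxyphenoxy)phenyl]methanol
Product: 5 [4-(2-methoxyphenoxy)benzyl]triphenylphosphonium bromide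
Conditions: PPh3·HBr, MeCN, reflux
Reagents that add atoms: triphenylphosphine hydrobromide, Br.c1ccc(cc1)P(c1ccccc1)c1ccccc1
Why: Phosphonium salt formation, in which the electron-rich p-aryloxybenzylic alcohol is activated by HBr and the benzylic carbon is captured by triphenylphosphine, is the usual one-step entry to benzylic Wittig salts.

Step 4
Reactants: 6 4-fluoro-3-hydroxybenzaldehyde
Product: 7 3-(benzyloxy)-4-fluorobenzaldehyde
Conditions: BnBr, K2CO3, acetone, reflux
Reagents that add atoms: benzyl bromide, BrCc1ccccc1
Why: Williamson etherification masks the phenol, whose phenoxide would otherwise deactivate the ring towards the following SNAr.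

Step 5
Reactants: 7 3-(benzyloxy)-4-fluorobenzaldehyde; 8 methyl 2-(3-hydroxyphenyl)acetate
Product: 9 methyl 2-{3-[2-(benzyloxy)-4-formylphenoxy]phenyl}acetate
Conditions: Cs2CO3, DMSO, 100 °C
Reagents that add atoms: none
Why: SNAr of the phenoxide of 8 on the fluoride para to the formyl group should proceed because carbonate deprotonates the phenol but hardly enolises the arylacetate ester.

Step 6
Reactants: 5 [4-(2-methoxyphenoxy)benzyl]triphenylphosphonium bromide; 9 methyl 2-{3-[2-(benzyloxy)-4-formylphenoxy]phenyl}acetate
Product: 10 stilbene methyl ester (E/Z mixture) joining rings B and C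
Conditions: K2CO3, 18-crown-6 (cat.), CH2Cl2, reflux
Reagents that add atoms: none
Why: Wittig olefination with a semi-stabilised benzylic ylide under mild solid–liquid phase-transfer conditions spares the methyl ester, and the alkene geometry is irrelevant because the double bond is hydrogenated next.

Step 7
Reactants: 10 stilbene methyl ester (E/Z mixture)
Product: 11 bibenzyl phenol methyl ester
Conditions: H2 (1 atm), 10% Pd/C, EtOAc–MeOH, rt
Reagents that add atoms: none
Why: Catalytic hydrogenation saturates the stilbene and hydrogenolyses the benzyl ether in one operation, while the diaryl ethers, the aryl methyl ether and the ester are inert.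

Step 8
Reactants: 11 bibenzyl phenol methyl ester
Product: 12 bibenzyl mesylate methyl ester
Conditions: MsCl, Et3N, CH2Cl2, 0 °C
Reagents that add atoms: methanesulfonyl chloride, CS(=O)(=O)Cl
Why: O-Sulfonylation of the phenol gives an acid-stable mesylate that protects the oxygen from acylation and deactivates ring C for the Friedel–Crafts step.

Step 9
Reactants: 12 bibenzyl mesylate methyl ester
Product: 13 open-chain arylacetic acid with ring C mesylate
Conditions: LiOH·H2O, THF–H2O, 0 °C to rt; then 1 M HCl
Reagents that add atoms: lithium hydroxide, [Li+].[OH-]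
Why: Saponification of an unhindered arylacetic methyl ester is fast at room temperature, whereas an aryl methanesulfonate needs hot concentrated alkali, so the ester should be cleaved selectively.

Step 10
Reactants: 13 open-chain arylacetic acid with ring C mesylate
Product: 15 20-membered macrocyclic ketone mesylate, via acyl trifluoroacetate 14 (not isolated)
Conditions: TFAA (excess), 85% H3PO4 (cat.), CH2Cl2, syringe-pump addition of 13 (final about 1 mM), rt
Reagents that add atoms: none
Why: The acid is converted in the flask into its acyl trifluoroacetate 14, which under acid catalysis reacts as an arylacetyl cation, attacks ring A at the carbon para to the methoxy group to give a Wheland intermediate and, after loss of the proton, leaves the aryl ketone. The closest known reaction type is the high-dilution intramolecular Friedel–Crafts acylation of aryl-substituted carboxylic acid derivatives to macrocyclic cyclophane ketones, together with the acylation of anisoles by arylacetic acids through mixed trifluoroacetic anhydrides to give deoxybenzoins. The 20-membered ring closes by C–C bond formation in the exo sense at the acyl carbon, the carbonyl oxygen ending outside the ring, and slow addition keeps the anhydride dilute enough for cyclisation to outrun oligomerisation. No stereocentre is formed. The step needs attack para to OMe and not para to the aryloxy oxygen of ring A (which would give a 21-membered isomer); the stronger donor OMe should secure this, since the aryloxy lone pair is shared with ring B. It also needs ring A to react before the other rings: ring C is deactivated by the mesylate and cannot be reached without an impossibly small meta-bridged ring, ring B offers only positions ortho to an aryloxy group that would give a strained 15-membered ring, and the activated positions of ring D lie on the ring that carries the tether.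

Step 11
Reactants: 15 20-membered macrocyclic ketone mesylate
Product: 16 pakyonol methanesulfonate
Conditions: Et3SiH (excess), TFA, CH2Cl2, rt
Reagents that add atoms: none
Why: Ionic hydrogenation, in which the protonated p-methoxyaryl ketone takes up hydride from the silane, the benzylic alcohol ionises to a cation stabilised by the para-methoxy group and a second hydride transfer gives the methylene, leaves the mesylate and the ethers untouched.

Step 12
Reactants: 16 pakyonol methanesulfonate
Product: 17 pakyonol
Conditions: KOH, MeOH–dioxane–H2O, reflux; then dilute HCl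
Reagents that add atoms: none
Why: Basic hydrolysis of the aryl methanesulfonate by attack of hydroxide at sulfur frees the phenol, and the methyl ether, the diaryl ethers and the bibenzyl bridges are stable to alkali.

**Compound list**
1 | guaiacol (2-methoxyphenol) | COc1ccccc1O | starting material
2 | 4-fluorobenzaldehyde | O=Cc1ccc(F)cc1 | starting material
3 | 4-(2-methoxyphenoxy)benzaldehyde | COc1ccccc1Oc1ccc(C=O)cc1 | intermediate
4 | [4-(2-methoxyphenoxy)phenyl]methanol | COc1ccccc1Oc1ccc(CO)cc1 | intermediate
5 | [4-(2-methoxyphenoxy)benzyl]triphenylphosphonium bromide | COc1ccccc1Oc1ccc(C[P+](c2ccccc2)(c2ccccc2)c2ccccc2)cc1.[Br-] | intermediate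
6 | 4-fluoro-3-hydroxybenzaldehyde | O=Cc1ccc(F)c(O)c1 | starting material
7 | 3-(benzyloxy)-4-fluorobenzaldehyde | O=Cc1ccc(F)c(OCc2ccccc2)c1 | intermediate
8 | methyl 2-(3-hydroxyphenyl)acetate | COC(=O)Cc1cccc(O)c1 | starting material
9 | methyl 2-{3-[2-(benzyloxy)-4-formylphenoxy]phenyl}acetate | COC(=O)Cc1cccc(Oc2ccc(C=O)cc2OCc2ccccc2)c1 | intermediate
10 | methyl 2-{3-[2-(benzyloxy)-4-{2-[4-(2-methoxyphenoxy)phenyl]ethenyl}phenoxy]phenyl}acetate (E/Z mixture, geometry not defined) | COC(=O)Cc1cccc(Oc2ccc(C=Cc3ccc(Oc4ccccc4OC)cc3)cc2OCc2ccccc2)c1 | intermediate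
11 | methyl 2-{3-[2-hydroxy-4-{2-[4-(2-methoxyphenoxy)phenyl]ethyl}phenoxy]phenyl}acetate | COC(=O)Cc1cccc(Oc2ccc(CCc3ccc(Oc4ccccc4OC)cc3)cc2O)c1 | intermediate
12 | methyl 2-{3-[2-(methanesulfonyloxy)-4-{2-[4-(2-methoxyphenoxy)phenyl]ethyl}phenoxy]phenyl}acetate | COC(=O)Cc1cccc(Oc2ccc(CCc3ccc(Oc4ccccc4OC)cc3)cc2OS(C)(=O)=O)c1 | intermediate
13 | 2-{3-[2-(methanesulfonyloxy)-4-{2-[4-(2-methoxyphenoxy)phenyl]ethyl}phenoxy]phenyl}acetic acid | COc1ccccc1Oc1ccc(cc1)CCc1ccc(c(OS(C)(=O)=O)c1)Oc1cccc(c1)CC(=O)O | intermediate
14 | mixed anhydride of 13 with trifluoroacetic acid (acyl trifluoroacetate) | COc1ccccc1Oc1ccc(cc1)CCc1ccc(c(OS(C)(=O)=O)c1)Oc1cccc(c1)CC(=O)OC(=O)C(F)(F)F | intermediate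
15 | 20-membered macrocyclic deoxybenzoin: pakyonol skeleton with C=O at the bridge carbon bonded to ring A (para to OMe) and OMs on ring C | COc1ccc2cc1Oc1ccc(cc1)CCc1ccc(c(OS(C)(=O)=O)c1)Oc1cccc(c1)CC2=O | intermediate
16 | pakyonol methanesulfonate (ring C O-mesylate) | COc1ccc2cc1Oc1ccc(cc1)CCc1ccc(c(OS(C)(=O)=O)c1)Oc1cccc(c1)CC2 | intermediate
17 | pakyonol | COc1ccc2cc1Oc1ccc(cc1)CCc1ccc(c(O)c1)Oc1cccc(c1)CC2 | target

**Count**
Total steps: 12. Longest linear sequence: 10 steps (steps 1, 2, 3, 6, 7, 8, 9, 10, 11, 12 from guaiacol).

**Steps most likely to fail**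

Step 10. Closure of a 20-membered ring is slow, so intermolecular acylation may build oligomers, and some attack para to the aryloxy oxygen of ring A may occur. The fallback makes the aryl–carbonyl bond between two molecules and closes the ring at the B–C bridge by an intramolecular Wittig reaction. It sets out from 9 and 5.
- Saponification of 9 (LiOH, THF–H2O) would give 2-{3-[2-(benzyloxy)-4-formylphenoxy]phenyl}acetic acid F1.
- Friedel–Crafts acylation of the phosphonium salt 5 with F1 (TFAA, cat. H3PO4, CH2Cl2–MeCN), again para to the methoxy group of ring A, would give the keto aldehyde phosphonium bromide F2.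
- Wittig olefination under high dilution (K2CO3, 18-crown-6, CH2Cl2, slow addition) would close the 20-membered ring as the macrocyclic stilbene ketone benzyl ether F3.
- Hydrogenation (H2, Pd/C, EtOAc) would saturate the alkene and remove the benzyl group to give the macrocyclic keto phenol F4.
- Mesylation of F4 (MsCl, Et3N, CH2Cl2) comes back to the route at 15.

Step 5. Displacement of a fluoride flanked by the electron-donating benzyloxy group may be sluggish, and at the temperature then required the arylacetate may condense with the aldehyde or lose its ester. The fallback replaces SNAr by a copper-catalysed Ullmann ether synthesis and sets out from 8. Purchased 4-bromo-3-hydroxybenzaldehyde F5 would be benzylated (BnBr, K2CO3, acetone) to 3-(benzyloxy)-4-bromobenzaldehyde F6. Coupling of F6 with 8 (CuI, N,N-dimethylglycine, Cs2CO3, dioxane, 90 °C) comes back to the route at 9.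

Step 11. The deoxygenation may stall at the benzylic alcohol stage, or the benzylic cation may be captured by a neighbouring arene across the ring. The fallback avoids a free cation and sets out from 15. Reduction with NaBH4 (THF–MeOH, 0 °C) would give the racemic macrocyclic benzylic alcohol F7. Hydrogenolysis of its p-methoxybenzylic C–O bond (H2, Pd/C, EtOAc–AcOH) comes back to the route at 16.

**Further compounds**
F1 | step 10 | 2-{3-[2-(benzyloxy)-4-formylphenoxy]phenyl}acetic acid | OC(=O)Cc1cccc(Oc2ccc(C=O)cc2OCc2ccccc2)c1
F2 | step 10 | {4-[5-(2-{3-[2-(benzyloxy)-4-formylphenoxy]phenyl}acetyl)-2-methoxyphenoxy]benzyl}triphenylphosphonium bromide | COc1ccc(cc1Oc1ccc(C[P+](c2ccccc2)(c2ccccc2)c2ccccc2)cc1)C(=O)Cc1cccc(Oc2ccc(C=O)cc2OCc2ccccc2)c1.[Br-]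
F3 | step 10 | macrocyclic stilbene ketone benzyl ether (E/Z mixture, geometry not defined) | COc1ccc2cc1Oc1ccc(cc1)C=Cc1ccc(c(OCc3ccccc3)c1)Oc1cccc(c1)CC2=O
F4 | step 10 | macrocyclic keto phenol (15 without the mesyl group) | COc1ccc2cc1Oc1ccc(cc1)CCc1ccc(c(O)c1)Oc1cccc(c1)CC2=O
F5 | step 5 | 4-bromo-3-hydroxybenzaldehyde (purchased) | O=Cc1ccc(Br)c(O)c1
F6 | step 5 | 3-(benzyloxy)-4-bromobenzaldehyde | O=Cc1ccc(Br)c(OCc2ccccc2)c1
F7 | step 11 | macrocyclic benzylic alcohol mesylate (racemic) | COc1ccc2cc1Oc1ccc(cc1)CCc1ccc(c(OS(C)(=O)=O)c1)Oc1cccc(c1)CC2O
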